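The vessel is closed, stirred and isothermal. In the larch run E forms the ring Q, while the sum E + Q, which I call the pool S (fraction of the E charged), falls.

- larch: E 2.8 M; run made earlier
- flask: E 2.0 M; time 1.0 h

- larch (time / min: Q / %, E / %): 1.50: 11.0, 67.2; 5.00: 17.9, 40.8; 20.0: 12.5, 20.9; 60.0: 5.5, 8.7

(scatter of a reading: 0.5 percentage points)

- the best time, 1.0 h at the latest, for Q
- the amount of Q, in percent of the E charged, at that time

In the larch run Q/E reads 0.598 and then 0.632, so I freeze it. If E is lost in pairs, a pool of frozen make-up loses in second order, and the reciprocal of S climbs above one in proportion to charged [E] and time. That climb per unit of [E] and time I call the pool constant G: 0.0360 /M/min at 60.0 min, and 0.0356 /M/min at 20.0 min. Earlier, with Q/E still climbing, the larch run gives a larger G, 0.0503 /M/min at 5.00 min. I assume G and Q/E at a given time carry over to a new charge. By this estimate the flask at 2.0 M has S = 66.6% at 5.00 min and Q = 20.3%, and I commit to a peak soon after that, at about that height. The forecast is later and higher than my reckoning, 0.15 h and 21%: “Q peaks where Q/E ≈ 0.6, at about 9 min”.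

The flask peaks at 6.33 min with 19.7% Q.

    E ⇌ Q (K = 0.470, k = 0.00180 /s)
    2 E → J (k = 6.50 × 10⁻⁴ /M/s)

By the ring step alone, both ways together, E and Q relax with a half-life of 2.05 min, short against the 1.0 h allowed. With the late G, the flask at 2.0 M should hold a pool of 18.8% at 1.00 h, and it holds 19.0%. For the neighbour flask at 0.80 M, the same G gives 36.7% at 1.00 h. That neighbour ends with E 24.4% and Q 12.0%, a pool of 36.4%.

Readings and results were generated by integration on assumed constants; noise was put on by code.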